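I decided to compare the flasks by one number and to reckon it from the earlier runs.

the same everywhere: gas 200 mM (held)

| charge | substrate | first nucleophile | temperature | remark | time |
|---|---|---|---|---|---|
| grey | 0.84 M | 0.46 M | 30 °C | run made earlier |  |
| amber | 0.84 M | 1.8 M | 50 °C | run made earlier |  |
| teal | 1.3 M | 0.924 M | 30 °C | run made earlier |  |
| Sunday's | 0.84 M | 0.924 M | 35 °C |  | 4.0 min |
| Monday's | 0.84 M | 0.924 M | 65 °C |  | 4.0 min |

| run | time / min | target / % | other capture product / % | substrate / % |
|---|---|---|---|---|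
| grey | 0.333 | 13.4 | 44.6 | 43.3 |
| grey | 1.00 | 20.4 | 71.8 | 6.8 |
| grey | 1.50 | 21.4 | 76.6 | 3.1 |
| grey | 2.50 | 22.5 | 77.7 | 0.6 |
| grey | 4.00 | 23.0 | 77.9 | 0.7 |
| grey | 5.00 | 19.8 | 78.3 | 1.4 |
| amber | 0.200 | 57.4 | 38.9 | 2.9 |
| amber | 0.333 | 59.7 | 41.2 | 0.6 |
| amber | 0.500 | 58.4 | 40.2 | 0 |
| amber | 1.00 | 56.7 | 43.1 | 0 |
| amber | 1.33 | 59.0 | 43.7 | 0 |
| amber | 2.50 | 59.0 | 40.9 | 1.0 |
| teal | 0.417 | 25.6 | 40.9 | 35.4 |
| teal | 0.667 | 28.6 | 53.2 | 17.6 |
| teal | 1.33 | 35.0 | 64.7 | 5.0 |
| teal | 2.50 | 34.1 | 64.9 | 0 |
| teal | 5.00 | 33.2 | 66.4 | 0.9 |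

(readings scatter by 1 percentage point)

- at the start none of the gas is in solution

- the flask with the highest share of target in all that became target or other capture product ("all alike" if they lie within 1.5 percentage points) (Sunday's / Monday's / all alike)
- share of target in all that became target or other capture product, Sunday's
- share of target in all that became target or other capture product, Monday's

Let B be the first nucleophile in M, Bc its charge, and Q the other capture product in M. If target forms against other capture product at the ratio rB, then r = ln(Bc/B)/Q. I took each run's reading at 2.50 min, a single reading with its scatter: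

grey: r = 0.811 L mol⁻¹
teal: r = 0.775 L mol⁻¹
amber: r = 0.937 L mol⁻¹

The grey and teal mean was 0.793 L mol⁻¹: the capture ratio, a selectivity factor, target made over other capture product made per molar of first nucleophile.

I went through the settings. Time should do little once substrate is spent, and grey's target read 22.5 % at 2.50 min and 23.0 % at 4.00 min, with substrate at 0.6 %. More first nucleophile should raise the share f = rB/(1+rB). More substrate should lower it by using up B, so I iterated on the mean B. Temperature is the one setting separating the two flasks. Amber's r, from the hotter run, went to Monday's.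

Sunday's: f = 42.3 % at the charge; then B = 0.746 M, f = 37.2 %
Monday's: f = 46.4 % at the charge; then B = 0.729 M, f = 40.6 %

I chose Monday's, ahead by 3.4 percentage points, beyond the margin. The forecast also chose Monday's. It gave 38 % for Sunday's against my 37.2 %, and 50 % for Monday's, higher than mine, on this ground: “Gas transfer probably cannot keep up”.

The simulation gave 36.6 % on Sunday's and 50.9 % on Monday's, so Monday's led and the forecast held.

    substrate ⇌ intermediate (K = 0.140, k = 0.0870 s⁻¹, Ea = 81.0 kJ mol⁻¹, ΔH = 10.0 kJ mol⁻¹)
    first nucleophile + intermediate → target (k = 1.30 L mol⁻¹ s⁻¹, Ea = 41.0 kJ mol⁻¹)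
    second nucleophile + intermediate → other capture product (k = 9.40 L mol⁻¹ s⁻¹, Ea = 43.0 kJ mol⁻¹)
    gas ⇌ second nucleophile, rate k4*(csat - [second nucleophile]) (kL = 1.70 s⁻¹)
    second nucleophile → decomposed reagent (k = 0.0250 s⁻¹, Ea = 72.0 kJ mol⁻¹)
    (constants at 35 °C)

Read back from these ends, r was 0.761 L mol⁻¹ on Sunday's, against 0.793 L mol⁻¹ from the earlier runs. On Monday's it was 1.50 L mol⁻¹, twice Sunday's. The neighbour, Sunday's flask with 2.3 M of first nucleophile, went through the same two rounds at Sunday's r:

f = 63.7 % at the charge; then B = 2.03 M, f = 60.7 %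

Its simulated share was 60.5 %.

The data are simulated with constants of no real substance, and the scatter is random.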